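**Retrosynthetic overview** (atoms are written C-1 to C-15 in germacrane numbering; plain numbers are compounds)

1. Lychnopholide 19 ⇐ acyclic bromo-enal 17, an oxidised farnesane chain that already carries the furanone and the angelate. One chromium-mediated step closes C-6–C-7 (the bond and polarity of germacrene biogenesis: electrophilic C-6, nucleophilic C-7) and then the 6,12-lactone, setting C-6 and C-7.
2. The 3(2H)-furanone ⇐ α′-hydroxy ynone 11 (1,3-diketone oxidation level). O-10 adds to C-3, as in the hemiketalisation–dehydration proposed for furanoheliangolides.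
3. 11 ⇐ acetylide of (Z)-enynol 8 (C-2 to C-6, C-15, 4Z alkene preset) + hydroxy lactone 7 (C-1, C-8, C-9, C-10, C-14). The lactone in 7 is only a temporary O-8–C-1 tether.
4. 7 ⇐ crotonaldehyde 1 + methyl 2-(bromomethyl)acrylate 2 (asymmetric allylation sets C-8; anti enolate hydroxylation sets C-10). Compound 2 is used a second time, in a cross-metathesis, for C-11 to C-13. Angelic acid 13 is attached before the ring closure.
5. Order of ring formation: furanone (step 5), then the ten-membered carbocycle and the α-methylene-γ-lactone together (step 9).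

Assumption: pure (Z)-3-methylpent-2-en-4-yn-1-ol and angelic acid are bought; the sense of induction of the chiral chromium catalyst in step 1 is taken by analogy, and the ligand enantiomer that gives the 4S carbinol is used.

**Step 1**
Reactants: 1 (E)-but-2-enal; 2 methyl 2-(bromomethyl)acrylate
Product: 5 (5S)-3-methylene-5-[(E)-prop-1-enyl]dihydrofuran-2(3H)-one, via silyl ether ester 3 (not isolated), via hydroxy ester 4 (not isolated)
Conditions: CrCl2 (10 mol %), chiral carbazole bis(oxazoline) ligand (12 mol %), Mn (2 equiv), Me3SiCl (2 equiv), Et3N (20 mol %), THF, rt; then 1 M HCl, THF, 0 °C to rt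
Reagents that add atoms: none
Why: Catalytic asymmetric Nozaki–Hiyama–Kishi 2-(alkoxycarbonyl)allylation, in which the allylchromium species from 2 adds 1,2 to the enal through a closed chair transition state on the chiral trivalent chromium complex and so sets C-8 (4S), after which acid removes the silyl group and closes the γ-lactone.

**Step 2**
Reactants: 5 (5S)-3-methylene-5-[(E)-prop-1-enyl]dihydrofuran-2(3H)-one
Product: 7 (3R,5S)-3-hydroxy-3-methyl-5-[(E)-prop-1-enyl]dihydrofuran-2(3H)-one, via potassium enolate 6 (not isolated)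
Conditions: KBH(s-Bu)3 (1.1 equiv), THF, −78 °C (slow addition of 5); then trans-2-(phenylsulfonyl)-3-phenyloxaziridine (1.3 equiv), −78 °C; then AcOH
Reagents that add atoms: trans-2-(phenylsulfonyl)-3-phenyloxaziridine, O=S(=O)(c1ccccc1)N1OC1c1ccccc1
Why: Reductive enolate α-hydroxylation (conjugate hydride reduction, then Davis oxidation), in which the oxaziridine attacks the tetrasubstituted lactone enolate 6 on the face anti to the C-5 propenyl group (1,3-induction in butyrolactone enolates) and so sets C-10 as 3R with the hydroxyl trans to the side chain.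

**Step 3**
Reactants: 8 (Z)-3-methylpent-2-en-4-yn-1-ol
Product: 9 (Z)-triethyl[(3-methylpent-2-en-4-yn-1-yl)oxy]silane
Conditions: Et3SiCl (1.1 equiv), imidazole (1.5 equiv), CH2Cl2, 0 °C to rt
Reagents that add atoms: triethylsilyl chloride, CC[Si](Cl)(CC)CC
Why: Standard silylation, needed because a free (Z)-enynol hydroxyl would add 5-exo to the alkyne in steps 4 and 5 and aromatise to a furan; no stereocentre is involved and the Z alkene is untouched.

**Step 4**
Reactants: 7 (3R,5S)-3-hydroxy-3-methyl-5-[(E)-prop-1-enyl]dihydrofuran-2(3H)-one; 9 (Z)-triethyl[(3-methylpent-2-en-4-yn-1-yl)oxy]silane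
Product: 11 (2Z,7R,9S,10E)-7,9-dihydroxy-3,7-dimethyl-1-(triethylsilyloxy)dodeca-2,10-dien-4-yn-6-one, via lithium acetylide 10 (not isolated)
Conditions: 9 (2.3 equiv), n-BuLi (2.2 equiv), THF, −78 °C; then 7, −78 to −40 °C; AcOH quench at −78 °C
Reagents that add atoms: none
Why: Acylation of a lithium acetylide by a γ-lactone, in which one equivalent of acetylide deprotonates the tertiary hydroxyl (returning recoverable 9), a second adds to the lactone carbonyl, and the lactolate resists over-addition until quench; both stereocentres are carried through unchanged and 11 equilibrates with its five-membered lactol.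

**Step 5**
Reactants: 11 (2Z,7R,9S,10E)-7,9-dihydroxy-3,7-dimethyl-1-(triethylsilyloxy)dodeca-2,10-dien-4-yn-6-one
Product: 12 (2R)-2-[(2S,3E)-2-hydroxypent-3-enyl]-2-methyl-5-[(2Z)-4-(triethylsilyloxy)but-2-en-2-yl]furan-3(2H)-one
Conditions: Ph3PAuNTf2 (5 mol %), CH2Cl2, rt
Reagents that add atoms: none
Why: Gold-catalysed 5-endo-dig hydroalkoxylation (oxa-Michael cycloisomerisation) of the α′-hydroxy ynone, in which the C-10 hydroxyl adds to the gold-activated β-carbon C-3 and protodeauration gives the 3(2H)-furanone, the synthetic equivalent of hemiketalisation–dehydration of a 10-hydroxy-1,3-diketone; C-10 and C-8 are unchanged.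

**Step 6**
Reactants: 12 (2R)-2-[(2S,3E)-2-hydroxypent-3-enyl]-2-methyl-5-[(2Z)-4-(triethylsilyloxy)but-2-en-2-yl]furan-3(2H)-one; 13 angelic acid
Product: 15 (2S,3E)-1-{(2R)-2-methyl-3-oxo-5-[(2Z)-4-(triethylsilyloxy)but-2-en-2-yl]-2,3-dihydrofuran-2-yl}pent-3-en-2-yl (2Z)-2-methylbut-2-enoate, via mixed anhydride 14 (not isolated)
Conditions: 13 (3 equiv), 2,4,6-trichlorobenzoyl chloride (3 equiv), Et3N (6 equiv), toluene, rt, 2 h; then 12, 80 °C
Reagents that add atoms: none
Why: Yamaguchi-type esterification run without DMAP, in which the only free hydroxyl attacks the unhindered angeloyl carbonyl of mixed anhydride 14 and the absence of a nucleophilic catalyst suppresses Z-to-E isomerisation to the tiglate; C-8 keeps its configuration because only the O–H bond reacts.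

**Step 7**
Reactants: 15 (2S,3E)-1-{(2R)-2-methyl-3-oxo-5-[(2Z)-4-(triethylsilyloxy)but-2-en-2-yl]-2,3-dihydrofuran-2-yl}pent-3-en-2-yl (2Z)-2-methylbut-2-enoate
Product: 16 (2S,3E)-1-{(2R)-2-methyl-3-oxo-5-[(2Z)-4-oxobut-2-en-2-yl]-2,3-dihydrofuran-2-yl}pent-3-en-2-yl (2Z)-2-methylbut-2-enoate
Conditions: (COCl)2 (4 equiv), DMSO (8 equiv), CH2Cl2, −78 to −40 °C; then Et3N, −78 to 0 °C
Reagents that add atoms: none
Why: Swern oxidation applied directly to a primary triethylsilyl ether, in which chlorodimethylsulfonium chloride cleaves the primary silyl ether in the flask and oxidises it to the aldehyde under cold, non-equilibrating conditions that keep the (Z)-enal geometry.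

**Step 8**
Reactants: 16 (2S,3E)-1-{(2R)-2-methyl-3-oxo-5-[(2Z)-4-oxobut-2-en-2-yl]-2,3-dihydrofuran-2-yl}pent-3-en-2-yl (2Z)-2-methylbut-2-enoate; 2 methyl 2-(bromomethyl)acrylate
Product: 17 methyl (2Z,4S)-2-(bromomethyl)-4-{[(2Z)-2-methylbut-2-enoyl]oxy}-5-{(2R)-2-methyl-3-oxo-5-[(2Z)-4-oxobut-2-en-2-yl]-2,3-dihydrofuran-2-yl}pent-2-enoate
Conditions: 2 (10 equiv), second-generation Hoveyda–Grubbs catalyst (2 × 7.5 mol %), 1,2-dichloroethane, 60 °C
Reagents that add atoms: none
Why: Olefin cross-metathesis between the propenyl group (the only non-conjugated, unhindered alkene) and the non-dimerising 1,1-disubstituted acrylate 2, a pairing known for methacrylates and α-methylene lactones; the trisubstituted enoate forms mainly with the chain trans to the ester, and either geometry gives the same allylmetal in step 9.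

**Step 9**
Reactants: 17 methyl (2Z,4S)-2-(bromomethyl)-4-{[(2Z)-2-methylbut-2-enoyl]oxy}-5-{(2R)-2-methyl-3-oxo-5-[(2Z)-4-oxobut-2-en-2-yl]-2,3-dihydrofuran-2-yl}pent-2-enoate
Product: 19 lychnopholide, via hydroxy ester 18 (not isolated)
Conditions: CrCl2 (6 equiv), degassed THF, 0.003 M, addition of 17 by syringe pump over 12 h, rt; H2O work-up; then p-TsOH·H2O (10 mol %), CH2Cl2, rt
Reagents that add atoms: none
Why: Intramolecular Nozaki–Hiyama–Kishi (Barbier) 2-(alkoxycarbonyl)allylation followed by lactonisation, in which divalent chromium inserts into the allylic bromide and the γ-carbon C-7 adds only to the C-6 aldehyde (not to the vinylogous-ester C-1) through a chair transition state whose (E)-allylchromium gives the 6,7-anti, trans-lactone relationship, while allylic 1,3-strain holds H-8 in the allyl plane with the ring tether on the aldehyde face and the angelate outward and so fixes C-7 relative to C-8, and acid then closes the 6,12-lactone.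

**Compound list**

1 | (E)-but-2-enal (crotonaldehyde) | C/C=C/C=O | starting material
2 | methyl 2-(bromomethyl)acrylate | C=C(CBr)C(=O)OC | starting material
3 | methyl (4S,5E)-2-methylene-4-(trimethylsilyloxy)hept-5-enoate | COC(=O)C(=C)C[C@H](O[Si](C)(C)C)/C=C/C | intermediate
4 | methyl (4S,5E)-4-hydroxy-2-methylenehept-5-enoate | COC(=O)C(=C)C[C@H](O)/C=C/C | intermediate
5 | (5S)-3-methylene-5-[(E)-prop-1-enyl]dihydrofuran-2(3H)-one | C=C1C[C@@H](/C=C/C)OC1=O | intermediate
6 | potassium (5S)-3-methyl-5-[(E)-prop-1-enyl]-4,5-dihydrofuran-2-olate | CC1=C([O-])O[C@H](/C=C/C)C1.[K+] | intermediate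
7 | (3R,5S)-3-hydroxy-3-methyl-5-[(E)-prop-1-enyl]dihydrofuran-2(3H)-one (hydroxyl trans to propenyl) | C[C@@]1(O)C[C@@H](/C=C/C)OC1=O | intermediate
8 | (Z)-3-methylpent-2-en-4-yn-1-ol | C#C/C(C)=C\CO | starting material
9 | (Z)-triethyl[(3-methylpent-2-en-4-yn-1-yl)oxy]silane | C#C/C(C)=C\CO[Si](CC)(CC)CC | intermediate
10 | lithium acetylide of 9 | [Li+].[C-]#C/C(C)=C\CO[Si](CC)(CC)CC | intermediate
11 | (2Z,7R,9S,10E)-7,9-dihydroxy-3,7-dimethyl-1-(triethylsilyloxy)dodeca-2,10-dien-4-yn-6-one | CC[Si](CC)(CC)OC/C=C(/C)C#CC(=O)[C@](C)(O)C[C@H](O)/C=C/C | intermediate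
12 | (2R)-2-[(2S,3E)-2-hydroxypent-3-enyl]-2-methyl-5-[(2Z)-4-(triethylsilyloxy)but-2-en-2-yl]furan-3(2H)-one | CC[Si](CC)(CC)OC/C=C(/C)C1=CC(=O)[C@@](C)(C[C@H](O)/C=C/C)O1 | intermediate
13 | angelic acid, (Z)-2-methylbut-2-enoic acid | C/C=C(/C)C(=O)O | starting material
14 | (Z)-2-methylbut-2-enoic 2,4,6-trichlorobenzoic anhydride | C/C=C(/C)C(=O)OC(=O)c1c(Cl)cc(Cl)cc1Cl | intermediate
15 | (2S,3E)-1-{(2R)-2-methyl-3-oxo-5-[(2Z)-4-(triethylsilyloxy)but-2-en-2-yl]-2,3-dihydrofuran-2-yl}pent-3-en-2-yl (2Z)-2-methylbut-2-enoate | CC[Si](CC)(CC)OC/C=C(/C)C1=CC(=O)[C@@](C)(C[C@H](OC(=O)/C(C)=C\C)/C=C/C)O1 | intermediate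
16 | (2S,3E)-1-{(2R)-2-methyl-3-oxo-5-[(2Z)-4-oxobut-2-en-2-yl]-2,3-dihydrofuran-2-yl}pent-3-en-2-yl (2Z)-2-methylbut-2-enoate | O=C/C=C(/C)C1=CC(=O)[C@@](C)(C[C@H](OC(=O)/C(C)=C\C)/C=C/C)O1 | intermediate
17 | methyl (2Z,4S)-2-(bromomethyl)-4-{[(2Z)-2-methylbut-2-enoyl]oxy}-5-{(2R)-2-methyl-3-oxo-5-[(2Z)-4-oxobut-2-en-2-yl]-2,3-dihydrofuran-2-yl}pent-2-enoate | O=C/C=C(/C)C1=CC(=O)[C@@](C)(C[C@H](OC(=O)/C(C)=C\C)/C=C(\CBr)C(=O)OC)O1 | intermediate
18 | methyl 2-[(4Z,6R,7S,8S,10R)-8-angeloyloxy-6-hydroxy-4,10-dimethyl-1-oxo-3,10-epoxycyclodeca-2,4-dien-7-yl]prop-2-enoate (germacrane numbering; same spatial arrangement as 19, the C-7 descriptor changes only because the lactone is open) | COC(=O)C(=C)[C@H]1[C@H](O)/C=C(/C)C2=CC(=O)[C@@](C)(C[C@@H]1OC(=O)/C(C)=C\C)O2 | intermediate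
19 | lychnopholide, (4Z,6R,7R,8S,10R)-8-angeloyloxy-1-oxo-3,10-epoxygermacra-2,4,11(13)-trien-12,6-olide | C=C1C(=O)O[C@@H]2/C=C(/C)C3=CC(=O)[C@@](C)(C[C@H](OC(=O)/C(C)=C\C)[C@@H]12)O3 | target

**Step count and risks**

Total step count: 9. Longest linear sequence: 8 (steps 1, 2, 4, 5, 6, 7, 8, 9 from crotonaldehyde); step 3 is a one-step side branch.

Most likely to fail, step 9 (chromium-mediated ring closure). The allylchromium carries a δ-angeloyloxy group and can lose it by vinylogous β-elimination to a diene before the slow medium-ring closure; the diastereoselectivity at C-6 and C-7 is predicted, not proven. Fallback: carry O-8 as a silyl ether and esterify last. It sets out from 12 and comes back at 19. Silylation of 12 (t-BuMe2SiOTf, 2,6-lutidine) gives (2R)-2-[(2S,3E)-2-(tert-butyldimethylsilyloxy)pent-3-enyl]-2-methyl-5-[(2Z)-4-(triethylsilyloxy)but-2-en-2-yl]furan-3(2H)-one F1. Swern oxidation, which attacks only the primary triethylsilyl ether, gives the enal (2Z)-3-{(5R)-5-[(2S,3E)-2-(tert-butyldimethylsilyloxy)pent-3-enyl]-5-methyl-4-oxo-4,5-dihydrofuran-2-yl}but-2-enal F2. Cross-metathesis with 2 gives methyl (2Z,4S)-2-(bromomethyl)-4-(tert-butyldimethylsilyloxy)-5-{(2R)-2-methyl-3-oxo-5-[(2Z)-4-oxobut-2-en-2-yl]-2,3-dihydrofuran-2-yl}pent-2-enoate F3. CrCl2 at high dilution gives the 8-O-silyl hydroxy ester F4, which acid lactonises to 8-O-(tert-butyldimethylsilyl)-8-deangeloyl-lychnopholide F5. HF·pyridine frees 8-deangeloyl-lychnopholide F6, and angeloylation with mixed anhydride 14 as in step 6 gives 19. The silyl ether is a far poorer leaving group than the ester, and F6 also serves for other C-8 esters.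

Second, step 8 (cross-metathesis). It joins an allylically acyloxylated internal alkene to an electron-poor 1,1-disubstituted acrylate to make a trisubstituted alkene, and conversion may be low. Fallback: build the acrylate by carbonyl chemistry. It sets out from 16 and comes back at 17. OsO4 (cat.)/NaIO4/2,6-lutidine attacks the isolated propenyl group in preference to the three conjugated, electron-poor alkenes; the intermediate (2S)-3,4-dihydroxy-1-{(2R)-2-methyl-3-oxo-5-[(2Z)-4-oxobut-2-en-2-yl]-2,3-dihydrofuran-2-yl}pentan-2-yl angelate F7 is cleaved in the same flask to the α-angeloyloxy aldehyde (2S)-1-{(2R)-2-methyl-3-oxo-5-[(2Z)-4-oxobut-2-en-2-yl]-2,3-dihydrofuran-2-yl}-3-oxopropan-2-yl angelate F8. A Morita–Baylis–Hillman reaction (methyl acrylate, DABCO, MeOH, 0 °C) occurs at the activated α-acyloxy aldehyde and not at the hindered β,β-disubstituted enal, giving methyl (4S)-3-hydroxy-2-methylene-4-{[(2Z)-2-methylbut-2-enoyl]oxy}-5-{(2R)-2-methyl-3-oxo-5-[(2Z)-4-oxobut-2-en-2-yl]-2,3-dihydrofuran-2-yl}pentanoate F9. NBS/Me2S then converts F9 with allylic transposition into 17. The weak point of this fallback is possible epimerisation at C-8 of F8 under DABCO.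

Third, step 2 (reductive hydroxylation). The enolate 6 can add to unreduced 5, and the facial selectivity that creates the quaternary C-10 carbinol may be modest. Fallback: replace the enolate route by a radical hydrogen-atom-transfer hydration. It sets out from 5 and comes back at 7. Mukaiyama-type conditions (Mn(dpm)3 cat., PhSiH3, O2, i-PrOH, 0 °C) put hydrogen on the exocyclic methylene and trap the tertiary α-radical with oxygen anti to the propenyl group, giving (3R,5S)-3-hydroperoxy-3-methyl-5-[(E)-prop-1-enyl]dihydrofuran-2(3H)-one F10. P(OEt)3 added to the same flask reduces F10 to 7, and the minor cis diastereomer is removed by chromatography.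

**Further compounds**

F1 | step 9 | (2R)-2-[(2S,3E)-2-(tert-butyldimethylsilyloxy)pent-3-enyl]-2-methyl-5-[(2Z)-4-(triethylsilyloxy)but-2-en-2-yl]furan-3(2H)-one | CC[Si](CC)(CC)OC/C=C(/C)C1=CC(=O)[C@@](C)(C[C@H](O[Si](C)(C)C(C)(C)C)/C=C/C)O1
F2 | step 9 | (2Z)-3-{(5R)-5-[(2S,3E)-2-(tert-butyldimethylsilyloxy)pent-3-enyl]-5-methyl-4-oxo-4,5-dihydrofuran-2-yl}but-2-enal | O=C/C=C(/C)C1=CC(=O)[C@@](C)(C[C@H](O[Si](C)(C)C(C)(C)C)/C=C/C)O1
F3 | step 9 | methyl (2Z,4S)-2-(bromomethyl)-4-(tert-butyldimethylsilyloxy)-5-{(2R)-2-methyl-3-oxo-5-[(2Z)-4-oxobut-2-en-2-yl]-2,3-dihydrofuran-2-yl}pent-2-enoate | O=C/C=C(/C)C1=CC(=O)[C@@](C)(C[C@H](O[Si](C)(C)C(C)(C)C)/C=C(\CBr)C(=O)OC)O1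
F4 | step 9 | methyl 2-[(4Z,6R,7S,8S,10R)-8-(tert-butyldimethylsilyloxy)-6-hydroxy-4,10-dimethyl-1-oxo-3,10-epoxycyclodeca-2,4-dien-7-yl]prop-2-enoate | COC(=O)C(=C)[C@H]1[C@H](O)/C=C(/C)C2=CC(=O)[C@@](C)(C[C@@H]1O[Si](C)(C)C(C)(C)C)O2
F5 | step 9 | 8-O-(tert-butyldimethylsilyl)-8-deangeloyl-lychnopholide | C=C1C(=O)O[C@@H]2/C=C(/C)C3=CC(=O)[C@@](C)(C[C@H](O[Si](C)(C)C(C)(C)C)[C@@H]12)O3
F6 | step 9 | 8-deangeloyl-lychnopholide (free C-8 alcohol) | C=C1C(=O)O[C@@H]2/C=C(/C)C3=CC(=O)[C@@](C)(C[C@H](O)[C@@H]12)O3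
F7 | step 8 | (2S)-3,4-dihydroxy-1-{(2R)-2-methyl-3-oxo-5-[(2Z)-4-oxobut-2-en-2-yl]-2,3-dihydrofuran-2-yl}pentan-2-yl (2Z)-2-methylbut-2-enoate (diol mixture) | O=C/C=C(/C)C1=CC(=O)[C@@](C)(C[C@H](OC(=O)/C(C)=C\C)C(O)C(C)O)O1
F8 | step 8 | (2S)-1-{(2R)-2-methyl-3-oxo-5-[(2Z)-4-oxobut-2-en-2-yl]-2,3-dihydrofuran-2-yl}-3-oxopropan-2-yl (2Z)-2-methylbut-2-enoate | O=C/C=C(/C)C1=CC(=O)[C@@](C)(C[C@H](OC(=O)/C(C)=C\C)C=O)O1
F9 | step 8 | methyl (4S)-3-hydroxy-2-methylene-4-{[(2Z)-2-methylbut-2-enoyl]oxy}-5-{(2R)-2-methyl-3-oxo-5-[(2Z)-4-oxobut-2-en-2-yl]-2,3-dihydrofuran-2-yl}pentanoate (both C-3 epimers) | O=C/C=C(/C)C1=CC(=O)[C@@](C)(C[C@H](OC(=O)/C(C)=C\C)C(O)C(=C)C(=O)OC)O1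
F10 | step 2 | (3R,5S)-3-hydroperoxy-3-methyl-5-[(E)-prop-1-enyl]dihydrofuran-2(3H)-one | C[C@@]1(OO)C[C@@H](/C=C/C)OC1=O
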